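**Plan**

1. Retrosynthetic cuts, in order: the C11 acetate; C11–C12 (vinylogous aldol of a C9 aldehyde with a senecioate dienolate); C9–C11 (carbonylation of a C9 enol triflate, the C8=C17 alkene arising by deconjugation); C3–C4 of ring A; then C10–C1 and C10–CH3, which leads back to (R)-carvone.
2. Forward: ring B is carvone; C10 is made quaternary by methylation, then 2-(methoxycarbonyl)allylation; ring A is closed by forming C3–C4 in a hydrogen-atom-transfer radical cyclisation; the helper ester at C2 is excised.
3. The C9 ketone is then converted into the C11 ester, the alkene is moved to C8=C17, and the side chain is joined at C11 and acetylated.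
4. Enabling feature: the gem-dimethyl carbon C4 of ring A sits on the ring-fusion methine C5, and ring B carries a one-carbon branch (C17) on C8 next to C9. Ring B plus C4 and its two methyls is therefore the carvone skeleton, so C4 can be generated as a tertiary radical from the isopropenyl group and C3 offered as the β-carbon of an acrylate hung on C10.
5. Stereochemistry: C5 from (R)-carvone; C10 by enolate alkylation anti to the isopropenyl group (this fixes the trans ring fusion); C9 by α-face protonation of a dienolate; C11 by Felkin–Anh addition to the C9 aldehyde; the 13E alkene from the vinylogous aldol.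

Key step: step 3

Remark: atoms are numbered as in the labdane skeleton (ring A = C1–C5, C10; ring B = C5–C10; C17 = exocyclic methylene carbon; C11 = acetoxy-bearing carbon). The target is read as methyl (11S,13E)-11-acetoxylabda-8(17),13-dien-15-oate with 5S,9S,10S configuration. Compound 3 is expected as a C6 epimer mixture and 7 and 8 as C2 epimer mixtures; both centres are erased later.

Step 1
Reactants: 1 (R)-(−)-carvone
Product: 3 (5R,6S)-2,6-dimethyl-5-(prop-1-en-2-yl)cyclohex-2-en-1-one (trans-6-methylcarvone), via carvone lithium enolate 2 (not isolated)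
Conditions: LiN(iPr)2 (commercial solution), THF, −78 °C; MeI, −78 → 0 °C
Reagents that add atoms: iodomethane, CI
Why: Kinetic α′-deprotonation of the enone at C6 gives the cross-conjugated lithium enolate, and its C-methylation (enolate alkylation) installs the future C20 methyl group; the C6 configuration is irrelevant because it is erased in step 2.

Step 2
Reactants: 3 (5R,6S)-2,6-dimethyl-5-(prop-1-en-2-yl)cyclohex-2-en-1-one; 4 methyl 2-(bromomethyl)prop-2-enoate
Product: 6 methyl 2-{[(1S,6S)-1,3-dimethyl-2-oxo-6-(prop-1-en-2-yl)cyclohex-3-en-1-yl]methyl}prop-2-enoate, via lithium enolate 5 (not isolated)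
Conditions: LiN(iPr)2 (commercial solution), THF, −78 → 0 °C; DMPU, then 4, −78 °C → rt
Reagents that add atoms: none
Why: Enolate alkylation with a highly reactive 2-(alkoxycarbonyl)allyl bromide (SN2 and SN2′ give the same product) should occur on the enolate face anti to the adjacent isopropenyl group, placing the acrylate arm trans and the methyl cis to it and so setting the quaternary carbon (future C10).

Step 3
Reactants: 6 methyl 2-{[(1S,6S)-1,3-dimethyl-2-oxo-6-(prop-1-en-2-yl)cyclohex-3-en-1-yl]methyl}prop-2-enoate
Product: 7 methyl (4aS,8aS)-4,4,7,8a-tetramethyl-8-oxo-1,2,3,4,4a,5,8,8a-octahydronaphthalene-2-carboxylate (C2 epimers)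
Conditions: Fe(acac)3 (30 mol %), PhSiH3 (2.5 equiv), EtOH/(CH2OH)2 5:1, 0.02 M, 60 °C
Reagents that add atoms: none
Why: The iron hydride generated from Fe(acac)3 and PhSiH3 transfers a hydrogen atom to the CH2 terminus of the electron-rich isopropenyl group, and the tertiary radical so formed at C4 adds to the unsubstituted β-carbon (C3) of the acrylate; the α-ester radical at C2 is then reduced by divalent iron to the enolate and protonated by the alcohol solvent. The closest known reaction type is the metal-hydride hydrogen-atom-transfer reductive olefin coupling, here an intramolecular Giese addition of an alkene-derived tertiary radical to an α-substituted acrylate. Ring A closes in the 6-endo-trig mode, and the 5-exo alternative is excluded because it would have to join the tertiary radical to the fully substituted, electronically mismatched α-carbon of the acceptor. No stereocentre of the target is created: C4 carries two methyl groups, the trans ring fusion is already fixed by C5 and C10, whose two arms are trans-diequatorial on ring B and can only bridge to a trans-decalin, and the new centre at C2 (set by unselective enolate protonation) is deleted in step 5. The step needs hydrogen-atom transfer to the isopropenyl group in preference to the two electron-poor alkenes, which the polarity of the hydride donor should secure, and it needs the ring B enone to stay out of the radical step, which is ensured because its β-carbon C7 could be reached from C4 only through a four-membered ring.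

Step 4
Reactants: 7 methyl (4aS,8aS)-4,4,7,8a-tetramethyl-8-oxo-1,2,3,4,4a,5,8,8a-octahydronaphthalene-2-carboxylate
Product: 8 (4aS,8aS)-4,4,7,8a-tetramethyl-8-oxo-1,2,3,4,4a,5,8,8a-octahydronaphthalene-2-carboxylic acid (C2 epimers)
Conditions: LiOH, THF/MeOH/H2O, 50 °C; then 1 M HCl
Reagents that add atoms: lithium hydroxide, [Li+].[OH-]
Why: Saponification of the secondary methyl ester frees the carboxylic acid needed for excision of the helper carbon; the C9 ketone has no α-hydrogen at C10, so no centre of consequence can epimerise.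

Step 5
Reactants: 8 (4aS,8aS)-4,4,7,8a-tetramethyl-8-oxo-1,2,3,4,4a,5,8,8a-octahydronaphthalene-2-carboxylic acid
Product: 9 (4aS,8aS)-2,5,5,8a-tetramethyl-4a,5,6,7,8,8a-hexahydronaphthalen-1(4H)-one
Conditions: 9-mesityl-10-phenylacridinium tetrafluoroborate (5 mol %), (PhS)2 (10 mol %), iPr2NEt (20 mol %), CF3CH2OH, blue LEDs, rt
Reagents that add atoms: none
Why: Photoredox hydrodecarboxylation: oxidation of the carboxylate by the excited acridinium and loss of CO2 give the secondary C2 radical, which takes a hydrogen atom from thiophenol formed in situ, so the activating group is removed and C2 becomes a plain CH2.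

Step 6
Reactants: 9 (4aS,8aS)-2,5,5,8a-tetramethyl-4a,5,6,7,8,8a-hexahydronaphthalen-1(4H)-one
Product: 11 (4aS,8aS)-2,5,5,8a-tetramethyl-3,4,4a,5,6,7,8,8a-octahydronaphthalen-1-yl trifluoromethanesulfonate, via lithium enolate 10 (not isolated)
Conditions: LiBH(sec-Bu)3 (L-Selectride), THF, −78 °C; PhNTf2, −78 → 0 °C; then aq NH4Cl
Reagents that add atoms: N-phenylbis(trifluoromethanesulfonimide), O=S(=O)(N(c1ccccc1)S(=O)(=O)C(F)(F)F)C(F)(F)F
Why: Conjugate hydride reduction of the enone, whose carbonyl is shielded by the quaternary C10, gives the C9–C8 enolate regiospecifically, and O-sulfonylation traps it as the tetrasubstituted enol triflate.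

Step 7
Reactants: 11 (4aS,8aS)-2,5,5,8a-tetramethyl-3,4,4a,5,6,7,8,8a-octahydronaphthalen-1-yl trifluoromethanesulfonate
Product: 12 methyl (4aS,8aS)-2,5,5,8a-tetramethyl-3,4,4a,5,6,7,8,8a-octahydronaphthalene-1-carboxylate
Conditions: Pd(OAc)2 (5 mol %), PPh3 (10 mol %), CO (1 atm), MeOH, Et3N, DMF, 65 °C
Reagents that add atoms: carbon monoxide, [C-]#[O+]; methanol, CO
Why: Palladium-catalysed alkoxycarbonylation (oxidative addition of zerovalent palladium into the C9–OTf bond, CO insertion, methanolysis) attaches C11 to C9 as the conjugated methyl ester.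

Step 8
Reactants: 12 methyl (4aS,8aS)-2,5,5,8a-tetramethyl-3,4,4a,5,6,7,8,8a-octahydronaphthalene-1-carboxylate
Product: 14 methyl (1S,4aS,8aS)-5,5,8a-trimethyl-2-methylidenedecahydronaphthalene-1-carboxylate, via lithium dienolate 13 (not isolated)
Conditions: LiN(iPr)2 (commercial solution), DMPU, THF, −78 °C; inverse quench into AcOH/THF, −78 °C
Reagents that add atoms: none
Why: Deconjugative protonation: the base should remove a proton from the C17 methyl group, which is held cis to the ester across the ring double bond, and kinetic α-protonation of the dienolate at C9 from the α-face, anti to the axial C10 methyl, should give the exocyclic C8=C17 alkene and the equatorial ester with 9S configuration.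

Step 9
Reactants: 14 methyl (1S,4aS,8aS)-5,5,8a-trimethyl-2-methylidenedecahydronaphthalene-1-carboxylate
Product: 15 [(1S,4aS,8aS)-5,5,8a-trimethyl-2-methylidenedecahydronaphthalen-1-yl]methanol
Conditions: LiAlH4, Et2O, 0 °C; aqueous NaOH work-up
Reagents that add atoms: none
Why: Hydride reduction of the ester to the primary alcohol is faster than any enolisation, so C9 and the exocyclic alkene should be untouched.

Step 10
Reactants: 15 [(1S,4aS,8aS)-5,5,8a-trimethyl-2-methylidenedecahydronaphthalen-1-yl]methanol
Product: 16 (1S,4aS,8aS)-5,5,8a-trimethyl-2-methylidenedecahydronaphthalene-1-carbaldehyde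
Conditions: Dess–Martin periodinane, pyridine, CH2Cl2, 0 °C → rt; used at once
Reagents that add atoms: none
Why: Dess–Martin oxidation under buffered, non-enolising conditions should give the β,γ-unsaturated aldehyde without epimerisation at C9 or migration of the C8=C17 double bond.

Step 11
Reactants: 17 methyl 3-methylbut-2-enoate
Product: 19 [(1-methoxy-3-methylbuta-1,3-dien-1-yl)oxy]trimethylsilane, via lithium dienolate 18 (not isolated)
Conditions: LiN(iPr)2 (commercial solution), THF, −78 °C; Me3SiCl, −78 °C → rt
Reagents that add atoms: chlorotrimethylsilane, C[Si](C)(C)Cl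
Why: γ-Deprotonation of the senecioate and O-silylation of the lithium dienolate give the silyl dienol ether (vinylogous ketene acetal) that carries C12–C16.

Step 12
Reactants: 16 (1S,4aS,8aS)-5,5,8a-trimethyl-2-methylidenedecahydronaphthalene-1-carbaldehyde; 19 [(1-methoxy-3-methylbuta-1,3-dien-1-yl)oxy]trimethylsilane
Product: 21 methyl (2E,5S)-5-hydroxy-3-methyl-5-[(1S,4aS,8aS)-5,5,8a-trimethyl-2-methylidenedecahydronaphthalen-1-yl]pent-2-enoate, via trimethylsilyl ether 20 (not isolated)
Conditions: B(C6F5)3 (20 mol %), CH2Cl2/Et2O, −78 °C; then 1 M HCl, THF, 0 °C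
Reagents that add atoms: none
Why: Vinylogous Mukaiyama aldol addition: the terminal CH2 of the silyl dienolate attacks the Lewis-acid-activated aldehyde to form C11–C12 and the conjugated enoate, expected as the E isomer, and the 11S centre should arise by Felkin–Anh addition anti to the quaternary C10 substituent of C9, the nucleophile passing the C9 hydrogen.

Step 13
Reactants: 21 methyl (2E,5S)-5-hydroxy-3-methyl-5-[(1S,4aS,8aS)-5,5,8a-trimethyl-2-methylidenedecahydronaphthalen-1-yl]pent-2-enoate
Product: 22 methyl (2E,5S)-5-acetoxy-3-methyl-5-[(1S,4aS,8aS)-5,5,8a-trimethyl-2-methylidenedecahydronaphthalen-1-yl]pent-2-enoate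
Conditions: Ac2O, pyridine, DMAP (cat.), CH2Cl2, rt
Reagents that add atoms: acetic anhydride, CC(=O)OC(C)=O
Why: DMAP-catalysed O-acylation of the secondary alcohol should give the target acetate without touching any stereocentre or the enoate.

**Compound list**

1 | (R)-(−)-carvone, (5R)-2-methyl-5-(prop-1-en-2-yl)cyclohex-2-en-1-one | CC1=CC[C@H](CC1=O)C(C)=C | starting material
2 | cross-conjugated lithium enolate of 1 (C1–C6 enolate) | CC1=CC[C@H](C=C1[O-])C(C)=C.[Li+] | intermediate
3 | (5R,6S)-2,6-dimethyl-5-(prop-1-en-2-yl)cyclohex-2-en-1-one (trans isomer drawn; C6 epimer expected alongside) | CC1=CC[C@H]([C@H](C)C1=O)C(C)=C | intermediate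
4 | methyl 2-(bromomethyl)prop-2-enoate | C=C(CBr)C(=O)OC | starting material
5 | lithium enolate of 3 (C1–C6 enolate) | CC1=CC[C@H](C(C)=C1[O-])C(C)=C.[Li+] | intermediate
6 | methyl 2-{[(1S,6S)-1,3-dimethyl-2-oxo-6-(prop-1-en-2-yl)cyclohex-3-en-1-yl]methyl}prop-2-enoate | CC1=CC[C@H]([C@](C)(CC(=C)C(=O)OC)C1=O)C(C)=C | intermediate
7 | methyl (4aS,8aS)-4,4,7,8a-tetramethyl-8-oxo-1,2,3,4,4a,5,8,8a-octahydronaphthalene-2-carboxylate (C2 epimers) | CC1=CC[C@H]2C(C)(C)CC(C(=O)OC)C[C@]2(C)C1=O | intermediate
8 | (4aS,8aS)-4,4,7,8a-tetramethyl-8-oxo-1,2,3,4,4a,5,8,8a-octahydronaphthalene-2-carboxylic acid (C2 epimers) | CC1=CC[C@H]2C(C)(C)CC(C(=O)O)C[C@]2(C)C1=O | intermediate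
9 | (4aS,8aS)-2,5,5,8a-tetramethyl-4a,5,6,7,8,8a-hexahydronaphthalen-1(4H)-one | CC1=CC[C@H]2C(C)(C)CCC[C@]2(C)C1=O | intermediate
10 | lithium (4aS,8aS)-2,5,5,8a-tetramethyl-3,4,4a,5,6,7,8,8a-octahydronaphthalen-1-olate | CC=1CC[C@H]2C(C)(C)CCC[C@]2(C)C=1[O-].[Li+] | intermediate
11 | (4aS,8aS)-2,5,5,8a-tetramethyl-3,4,4a,5,6,7,8,8a-octahydronaphthalen-1-yl trifluoromethanesulfonate | CC=1CC[C@H]2C(C)(C)CCC[C@]2(C)C=1OS(=O)(=O)C(F)(F)F | intermediate
12 | methyl (4aS,8aS)-2,5,5,8a-tetramethyl-3,4,4a,5,6,7,8,8a-octahydronaphthalene-1-carboxylate | CC=1CC[C@H]2C(C)(C)CCC[C@]2(C)C=1C(=O)OC | intermediate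
13 | lithium dienolate of 12 (deprotonated at C17; C9=C11 enolate with C8=C17 methylidene) | C=C1CC[C@H]2C(C)(C)CCC[C@]2(C)C1=C([O-])OC.[Li+] | intermediate
14 | methyl (1S,4aS,8aS)-5,5,8a-trimethyl-2-methylidenedecahydronaphthalene-1-carboxylate | C=C1CC[C@H]2C(C)(C)CCC[C@]2(C)[C@H]1C(=O)OC | intermediate
15 | [(1S,4aS,8aS)-5,5,8a-trimethyl-2-methylidenedecahydronaphthalen-1-yl]methanol | C=C1CC[C@H]2C(C)(C)CCC[C@]2(C)[C@H]1CO | intermediate
16 | (1S,4aS,8aS)-5,5,8a-trimethyl-2-methylidenedecahydronaphthalene-1-carbaldehyde | C=C1CC[C@H]2C(C)(C)CCC[C@]2(C)[C@H]1C=O | intermediate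
17 | methyl 3-methylbut-2-enoate | CC(C)=CC(=O)OC | starting material
18 | lithium dienolate of 17 | C=C(C)C=C([O-])OC.[Li+] | intermediate
19 | [(1-methoxy-3-methylbuta-1,3-dien-1-yl)oxy]trimethylsilane | C=C(C)C=C(OC)O[Si](C)(C)C | intermediate
20 | methyl (2E,5S)-3-methyl-5-[(1S,4aS,8aS)-5,5,8a-trimethyl-2-methylidenedecahydronaphthalen-1-yl]-5-[(trimethylsilyl)oxy]pent-2-enoate | C=C1CC[C@H]2C(C)(C)CCC[C@]2(C)[C@H]1[C@H](C/C(C)=C/C(=O)OC)O[Si](C)(C)C | intermediate
21 | methyl (2E,5S)-5-hydroxy-3-methyl-5-[(1S,4aS,8aS)-5,5,8a-trimethyl-2-methylidenedecahydronaphthalen-1-yl]pent-2-enoate | C=C1CC[C@H]2C(C)(C)CCC[C@]2(C)[C@H]1[C@H](C/C(C)=C/C(=O)OC)O | intermediate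
22 | methyl (2E,5S)-5-acetoxy-3-methyl-5-[(1S,4aS,8aS)-5,5,8a-trimethyl-2-methylidenedecahydronaphthalen-1-yl]pent-2-enoate | C=C1CC[C@H]2C(C)(C)CCC[C@]2(C)[C@H]1[C@H](C/C(C)=C/C(=O)OC)OC(C)=O | target

**Step count**

Total: 13 steps. Longest linear sequence: 12 steps (steps 1–10, 12 and 13); step 11 prepares the side-chain fragment separately.

**Steps most likely to fail**

Step 3. The C4 radical may be quenched by a second hydrogen-atom transfer before it cyclises, or the hydride may attack the acrylate first. The fallback sets out from 6 and comes back at 7. Markovnikov addition of HBr to the isopropenyl group (HBr, CH2Cl2, −78 °C) should give the tertiary bromide methyl 2-{[(1S,6R)-6-(2-bromopropan-2-yl)-1,3-dimethyl-2-oxocyclohex-3-en-1-yl]methyl}prop-2-enoate F1, used crude. Slow addition of Bu3SnH with AIBN in benzene at 80 °C would then generate the same C4 radical by bromine-atom abstraction in a tin hydride chain. The hydrogen donor is kept at low stationary concentration there, so the 6-endo Giese closure to 7 can outrun reduction.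

Step 8. The base may remove a ring proton at C7 in competition with the C17 methyl proton, or the product may reconjugate during the quench. The fallback sets out from 12 and comes back at 14. Irradiation at 254 nm in hexane with catalytic 1,2-dimethylimidazole (photochemical deconjugation of an α,β-unsaturated ester) triggers a 1,5-hydrogen shift in the excited ester. That shift can reach only the C17 methyl group held cis to the carbonyl, and gives the dienol methoxy[(4aS,8aS)-5,5,8a-trimethyl-2-methylideneoctahydronaphthalen-1(2H)-ylidene]methanol F2. Reketonisation of F2 at C9 from the α-face under neutral conditions would give 14.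

Step 12. Facial selectivity at C11 may be poor, the E/Z geometry may erode, and the sensitive β,γ-unsaturated aldehyde may isomerise under Lewis acid. The fallback sets out from 16 and comes back at 21.
- Catalyst-controlled propargylation (allenylboronic acid pinacol ester, chiral phosphoric acid TRIP, toluene, 0 °C; the catalyst enantiomer that delivers the 11S alcohol to be chosen in a test reaction) would give (1S)-1-[(1S,4aS,8aS)-5,5,8a-trimethyl-2-methylidenedecahydronaphthalen-1-yl]but-3-yn-1-ol F3.
- Negishi carboalumination and iodination (AlMe3, Cp2ZrCl2 cat., CH2Cl2, rt; then I2, THF, −30 °C) would fix the alkene geometry by syn-carbometalation and give (1S,3E)-4-iodo-3-methyl-1-[(1S,4aS,8aS)-5,5,8a-trimethyl-2-methylidenedecahydronaphthalen-1-yl]but-3-en-1-ol F4.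
- Palladium-catalysed methoxycarbonylation (Pd(OAc)2, PPh3, CO, MeOH, Et3N) would convert F4 into 21 with retention of geometry; the hydroxyl group sits trans to the acyl-palladium carbon and should not lactonise.

**Further compounds**

F1 | step 3 | methyl 2-{[(1S,6R)-6-(2-bromopropan-2-yl)-1,3-dimethyl-2-oxocyclohex-3-en-1-yl]methyl}prop-2-enoate | CC1=CC[C@H]([C@](C)(CC(=C)C(=O)OC)C1=O)C(C)(C)Br
F2 | step 8 | methoxy[(4aS,8aS)-5,5,8a-trimethyl-2-methylideneoctahydronaphthalen-1(2H)-ylidene]methanol | C=C1CC[C@H]2C(C)(C)CCC[C@]2(C)C1=C(O)OC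
F3 | step 12 | (1S)-1-[(1S,4aS,8aS)-5,5,8a-trimethyl-2-methylidenedecahydronaphthalen-1-yl]but-3-yn-1-ol | C=C1CC[C@H]2C(C)(C)CCC[C@]2(C)[C@H]1[C@H](CC#C)O
F4 | step 12 | (1S,3E)-4-iodo-3-methyl-1-[(1S,4aS,8aS)-5,5,8a-trimethyl-2-methylidenedecahydronaphthalen-1-yl]but-3-en-1-ol | C=C1CC[C@H]2C(C)(C)CCC[C@]2(C)[C@H]1[C@H](C/C(C)=C/I)O
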